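**Plan**

1. Numbering: each half is numbered as a naphthalene (quinone half C1–C8a with ethyl on C2 and the ether oxygen on C3; trione half primed, ethyl and ether oxygen on C2'). The target is the dehydro-dimer of one monomer, a 2-ethyl-3-hydroxy-5,6,8-trioxygenated 1,4-naphthoquinone.
2. Cuts, in order: the C2'–O ether bond between the halves (oxidative dearomatising C–O coupling of two monomer molecules); C1–C2 of the quinone ring; C3–C4 (allenyl anion plus benzocyclobutenedione); the four-membered ring (aryne [2+2]).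
3. Enabling feature: in the quinone ring, C1(=O) sits on aromatic C8a, C4(=O) on C4a, and C2=C3 is an enol-ether alkene. This is the closed form of an o-quinoid ketene (C1=C8a, C4a=C4) carrying a 1-alkoxyallene (C3=C2), i.e. the ring-opened form of a strained 2-allenyl-2-hydroxybenzocyclobutenone.
4. Forward: benzene ring (bought) → cyclobutene ring and 1,2-dione in one regioconvergent operation (aryne + ketene silyl acetal, hydrolysis, oxidation) → allenyl carbinol → strain-release 4π opening / 6π closure gives the quinone ring with ethyl and oxygen in place → O-demethylation → dimerisation → debenzylation.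
5. Stereochemistry: the single centre C2' (S) is created in the dimerisation, under control of a C2-symmetric chiral aryl-λ3-iodane that carries both monomer units as ligands.

Key step: step 7

Assumption: the sense of induction of the lactamide iodane in step 9 cannot be assigned beforehand; the reagent can be made from either lactic acid enantiomer, and the form found to furnish (S)-21 is the one used.

**Step 1**
Reactants: 1 benzene-1,2,4-triyl triacetate
Product: 2 1,2,4-tris(benzyloxy)benzene
Conditions: BnBr, K2CO3, MeOH (6 equiv), DMF, 60 °C, argon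
Reagents that add atoms: benzyl bromide, BrCc1ccccc1
Why: Carbonate-mediated methanolysis frees the three phenoxides under argon and Williamson O-benzylation traps them at once, before the air-sensitive triol can oxidise.

**Step 2**
Reactants: 2 1,2,4-tris(benzyloxy)benzene
Product: 3 1-bromo-2,4,5-tris(benzyloxy)benzene
Conditions: NBS, MeCN, 0 °C → rt
Reagents that add atoms: N-bromosuccinimide, O=C1CCC(=O)N1Br
Why: Electrophilic aromatic bromination should go to C5, the only free position that is para to one benzyloxy group, ortho to another and not flanked on both sides.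

**Step 3**
Reactants: 3 1-bromo-2,4,5-tris(benzyloxy)benzene; 4 tris(trimethylsiloxy)ethene
Product: 10 2,3,5-tris(benzyloxy)bicyclo[4.2.0]octa-1,3,5-triene-7,8-dione, via 3,4,6-tris(benzyloxy)benzyne 5 (not isolated), via first tris(trimethylsiloxy) cycloadduct 6 (not isolated), via regioisomeric tris(trimethylsiloxy) cycloadduct 7 (not isolated), via first ketol 8 (not isolated), via regioisomeric ketol 9 (not isolated)
Conditions: LiTMP (n-BuLi + 2,2,6,6-tetramethylpiperidine), 4 (3 equiv), THF, −78 → −20 °C; 1 M HCl, THF, 0 °C; extractive work-up, then Dess–Martin periodinane, CH2Cl2, rt (ketol mixture taken on without purification)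
Reagents that add atoms: none
Why: ortho-Lithiation between Br and OBn and loss of LiBr gives the aryne, which undergoes the polar [2+2] cycloaddition typical of arynes with ketene silyl acetals in both orientations (each aryne carbon has an ortho benzyloxy group, so no single orientation can be counted on), acid hydrolysis of the silyl acetals gives the two α-ketols, and neutral Dess–Martin oxidation of the unseparated mixture converges on one dione because both four-ring carbons end as C=O, with benzyl ethers and the strained ring left untouched.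

**Step 4**
Reactants: 11 but-2-yn-1-ol
Product: 12 1-methoxybut-2-yne
Conditions: NaH, MeI, THF, 0 °C → rt
Reagents that add atoms: iodomethane, CI
Why: Williamson ether synthesis on a primary propargylic alkoxide.

**Step 5**
Reactants: 12 1-methoxybut-2-yne
Product: 13 1-methoxybuta-1,2-diene
Conditions: KOtBu (10 mol %), THF, 50 °C, short contact; distil from the base
Reagents that add atoms: none
Why: Base-catalysed propargyl-to-allenyl prototropic isomerisation through the oxygen-stabilised propargyl/allenyl anion gives the alkoxyallene, and catalytic base with short contact is meant to stop before further isomerisation to 1-methoxybuta-1,3-diene.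

**Step 6**
Reactants: 13 1-methoxybuta-1,2-diene; 10 2,3,5-tris(benzyloxy)bicyclo[4.2.0]octa-1,3,5-triene-7,8-dione
Product: 15 2,3,5-tris(benzyloxy)-8-hydroxy-8-(1-methoxybuta-1,2-dien-1-yl)bicyclo[4.2.0]octa-1,3,5-trien-7-one, via 1-lithio-1-methoxybuta-1,2-diene 14 (not isolated)
Conditions: n-BuLi, THF, −78 → −40 °C; then 10 (1.0 equiv), THF, −78 °C; H2O quench at −78 °C
Reagents that add atoms: none
Why: Alkoxyallenes are lithiated at C1 (sp2 C–H next to oxygen) and the anion adds through C1 to ketones (1,2-addition); of the two carbonyls of 10, C8 is conjugated to only one ortho benzyloxy donor (twisted by its neighbour) while C7 is deactivated by an ortho and a para benzyloxy donor, so addition is expected at C8, the resulting alkoxide protects C7 from a second addition, and the cold quench prevents anion-accelerated ring opening.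

**Step 7**
Reactants: 15 2,3,5-tris(benzyloxy)-8-hydroxy-8-(1-methoxybuta-1,2-dien-1-yl)bicyclo[4.2.0]octa-1,3,5-trien-7-one
Product: 18 5,6,8-tris(benzyloxy)-2-ethyl-3-methoxy-1,4-naphthoquinone, via allenyl o-quinoid ketene 16 (not isolated), via 2-ethylidene-4-hydroxynaphthalenone 17 (not isolated)
Conditions: PhMe (degassed), 110 °C
Reagents that add atoms: none
Why: Heating breaks the σ-bond between the carbonyl carbon (future C1) and the carbinol carbon (future C4) of the four-membered ring in a conrotatory 4π-electrocyclic opening, paid for by release of cyclobutenone strain, in which the donor hydroxyl rotates outward, so that o-quinoid ketene 16 (C1=C8a, C4a=C4) forms with the methoxyallenyl group turned toward the ketene. A thermal disrotatory 6π-electrocyclisation of C1=C8a, C4a=C4 and the proximal allene bond C3=C2 then joins ketene carbon C1 to the central allene carbon C2, closing the six-membered quinone ring and restoring the benzene ring (17), and proton transfer from O4–H to the ethylidene carbon gives quinone 18 with no oxidant. The closest known reaction type is the thermal ring expansion of 4-allenyl- and 4-alkenyl-4-hydroxycyclobutenones and of 2-alkenyl-2-hydroxybenzocyclobutenones to quinones (Moore-type rearrangement). No stereocentre is created, and the carbinol centre and allene axis of 15 are erased. The step needs torquoselectivity (hydroxyl out, allene in, which also keeps the hydroxyl away from the ketene and so prevents lactone formation) and closure at the central rather than the terminal allene carbon (only the former gives an unstrained six-membered ring); the positions of ethyl, methoxy and the three benzyloxy groups are already fixed by the carbinol.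

**Step 8**
Reactants: 18 5,6,8-tris(benzyloxy)-2-ethyl-3-methoxy-1,4-naphthoquinone
Product: 19 5,6,8-tris(benzyloxy)-2-ethyl-3-hydroxy-1,4-naphthoquinone
Conditions: 1 M NaOH, THF/MeOH, rt, argon; then 1 M HCl
Reagents that add atoms: sodium hydroxide, [Na+].[OH-]
Why: The 3-methoxy group is a vinylogous ester and is saponified by addition–elimination of hydroxide at C3, aryl benzyl ethers are inert, and argon excludes oxidative ring contraction of the hydroxyquinone anion.

**Step 9**
Reactants: 19 5,6,8-tris(benzyloxy)-2-ethyl-3-hydroxy-1,4-naphthoquinone (two molecules)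
Product: 21 (S)-5,6,8-tris(benzyloxy)-2-{[5,6,8-tris(benzyloxy)-2-ethyl-1,4-dioxo-1,4-dihydronaphthalen-3-yl]oxy}-2-ethylnaphthalene-1,3,4(2H)-trione, via bis(quinonyloxy)aryl-λ3-iodane 20 (not isolated)
Conditions: C2-symmetric ArI(OAc)2 (0.5 equiv; its enantiomer chosen for the (S)-dimer; Ar = 2,6-bis[1-(mesitylamino)-1-oxopropan-2-yloxy]phenyl), PhCl, 25 °C, AcOH removed in vacuo; then CH2Cl2, −40 → 0 °C
Reagents that add atoms: none
Why: Proposed new method: the 3-hydroxyl of 19 is a vinylogous carboxylic acid and should exchange for acetate on trivalent iodine when acetic acid is removed, placing two quinonyloxy units on one iodine as O-bound enolates (20); ionisation of one ligand gives an aryl(enolato)iodonium/quinonyloxide ion pair, and the oxygen of the released vinylogous carboxylate attacks the ethyl-bearing enolate carbon C2' of the ligand still on iodine in an SN2'-type reductive displacement of the iodoarene, which forms the C2'–O bond and the 1,3,4-trione; the lactamide arms of the C2-symmetric iodoarene fold around iodine through N–H···O hydrogen bonds and are meant to shield one face of the planar C2'=C3' enolate, which is how the (S)-centre is to be set; attack through O3 rather than the peri-flanked O1 of the ambident anion, and on C2' rather than by C–C coupling, is favoured sterically, and removal of acetic acid suppresses acetoxylation; the closest known reaction types are chiral aryl-λ3-iodane-mediated dearomatising spirolactonisation of naphthols by carboxylate nucleophiles, α-oxygenation of 1,3-dicarbonyl compounds with (diacyloxyiodo)arenes, and the racemic dehydrodimerisation of 3-alkyl-2-hydroxy-1,4-naphthoquinones by PbO2.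

**Step 10**
Reactants: 21 (S)-hexabenzyl dimer
Product: 22 (S)-2-ethyl-2-[(2-ethyl-5,6,8-trihydroxy-1,4-dioxo-1,4-dihydronaphthalen-3-yl)oxy]-5,6,8-trihydroxynaphthalene-1,3,4(2H)-trione
Conditions: BCl3, C6HMe5, CH2Cl2, −78 °C; aqueous work-up
Reagents that add atoms: none
Why: Lewis-acid debenzylation with pentamethylbenzene as benzyl-cation scavenger is non-reductive and non-basic, which matters because reduction of the trione to its enediol would expel the quinonyloxy group and base would trigger benzilic-acid-type ring contraction; the quaternary centre has no enolisable hydrogen and is not touched.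

**Compound list**

1 | benzene-1,2,4-triyl triacetate | CC(=O)Oc1ccc(OC(C)=O)c(OC(C)=O)c1 | starting material
2 | 1,2,4-tris(benzyloxy)benzene | C(Oc1ccc(OCc2ccccc2)c(OCc2ccccc2)c1)c1ccccc1 | intermediate
3 | 1-bromo-2,4,5-tris(benzyloxy)benzene | Brc1cc(OCc2ccccc2)c(OCc2ccccc2)cc1OCc1ccccc1 | intermediate
4 | tris(trimethylsiloxy)ethene | C[Si](C)(C)OC=C(O[Si](C)(C)C)O[Si](C)(C)C | starting material
5 | 3,4,6-tris(benzyloxy)benzyne | C1#CC(OCc2ccccc2)=C(OCc2ccccc2)C=C1OCc1ccccc1 | intermediate
6 | 2,4,5-tris(benzyloxy)-7,7,8-tris(trimethylsiloxy)bicyclo[4.2.0]octa-1,3,5-triene (racemic) | C[Si](C)(C)OC1(O[Si](C)(C)C)C(O[Si](C)(C)C)c2c(OCc3ccccc3)cc(OCc3ccccc3)c(OCc3ccccc3)c12 | intermediate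
7 | 2,3,5-tris(benzyloxy)-7,7,8-tris(trimethylsiloxy)bicyclo[4.2.0]octa-1,3,5-triene (racemic) | C[Si](C)(C)OC1C(O[Si](C)(C)C)(O[Si](C)(C)C)c2c(OCc3ccccc3)cc(OCc3ccccc3)c(OCc3ccccc3)c12 | intermediate
8 | 2,4,5-tris(benzyloxy)-8-hydroxybicyclo[4.2.0]octa-1,3,5-trien-7-one (racemic) | O=C1C(O)c2c(OCc3ccccc3)cc(OCc3ccccc3)c(OCc3ccccc3)c12 | intermediate
9 | 2,3,5-tris(benzyloxy)-8-hydroxybicyclo[4.2.0]octa-1,3,5-trien-7-one (racemic) | OC1C(=O)c2c(OCc3ccccc3)cc(OCc3ccccc3)c(OCc3ccccc3)c12 | intermediate
10 | 2,3,5-tris(benzyloxy)bicyclo[4.2.0]octa-1,3,5-triene-7,8-dione | O=C1C(=O)c2c(OCc3ccccc3)cc(OCc3ccccc3)c(OCc3ccccc3)c12 | intermediate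
11 | but-2-yn-1-ol | CC#CCO | starting material
12 | 1-methoxybut-2-yne | CC#CCOC | intermediate
13 | 1-methoxybuta-1,2-diene (racemic) | CC=C=COC | intermediate
14 | 1-lithio-1-methoxybuta-1,2-diene | [Li]C(OC)=C=CC | intermediate
15 | 2,3,5-tris(benzyloxy)-8-hydroxy-8-(1-methoxybuta-1,2-dien-1-yl)bicyclo[4.2.0]octa-1,3,5-trien-7-one (diastereomer mixture, racemic) | CC=C=C(OC)C1(O)C(=O)c2c(OCc3ccccc3)cc(OCc3ccccc3)c(OCc3ccccc3)c12 | intermediate
16 | o-quinoid ketene, hydroxyl outward, methoxyallenyl toward the ketene | O=C=C1/C(=C(/O)C(OC)=C=CC)C(OCc2ccccc2)=C(OCc2ccccc2)C=C1OCc1ccccc1 | intermediate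
17 | 5,6,8-tris(benzyloxy)-2-ethylidene-4-hydroxy-3-methoxynaphthalen-1(2H)-one | CC=C1C(=O)c2c(OCc3ccccc3)cc(OCc3ccccc3)c(OCc3ccccc3)c2C(O)=C1OC | intermediate
18 | 5,6,8-tris(benzyloxy)-2-ethyl-3-methoxy-1,4-naphthoquinone | CCC1=C(OC)C(=O)c2c(OCc3ccccc3)c(OCc3ccccc3)cc(OCc3ccccc3)c2C1=O | intermediate
19 | 5,6,8-tris(benzyloxy)-2-ethyl-3-hydroxy-1,4-naphthoquinone | CCC1=C(O)C(=O)c2c(OCc3ccccc3)c(OCc3ccccc3)cc(OCc3ccccc3)c2C1=O | intermediate
20 | {2,6-bis[1-(mesitylamino)-1-oxopropan-2-yloxy]phenyl}bis{[5,6,8-tris(benzyloxy)-2-ethyl-1,4-dioxo-1,4-dihydronaphthalen-3-yl]oxy}-λ3-iodane (one enantiomer, C2-symmetric, drawn without its configuration) | CCC1=C(OI(OC2=C(CC)C(=O)c3c(OCc4ccccc4)cc(OCc4ccccc4)c(OCc4ccccc4)c3C2=O)c2c(OC(C)C(=O)Nc3c(C)cc(C)cc3C)cccc2OC(C)C(=O)Nc2c(C)cc(C)cc2C)C(=O)c2c(OCc3ccccc3)c(OCc3ccccc3)cc(OCc3ccccc3)c2C1=O | intermediate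
21 | (S)-5,6,8-tris(benzyloxy)-2-{[5,6,8-tris(benzyloxy)-2-ethyl-1,4-dioxo-1,4-dihydronaphthalen-3-yl]oxy}-2-ethylnaphthalene-1,3,4(2H)-trione | CCC1=C(O[C@]2(CC)C(=O)C(=O)c3c(OCc4ccccc4)c(OCc4ccccc4)cc(OCc4ccccc4)c3C2=O)C(=O)c2c(OCc3ccccc3)c(OCc3ccccc3)cc(OCc3ccccc3)c2C1=O | intermediate
22 | (S)-2-ethyl-2-[(2-ethyl-5,6,8-trihydroxy-1,4-dioxo-1,4-dihydronaphthalen-3-yl)oxy]-5,6,8-trihydroxynaphthalene-1,3,4(2H)-trione | CCC1=C(O[C@]2(CC)C(=O)C(=O)c3c(O)c(O)cc(O)c3C2=O)C(=O)c2c(O)c(O)cc(O)c2C1=O | target

**Totals**

Total step count: 10. Longest linear sequence: 8 (steps 1–3 and 6–10; steps 4–5 make the allene).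

**Steps most likely to fail**

Step 9. Ligand coupling on iodine may lose chemoselectivity (acetate or carbon attack on the iodine-bound enolate, over-oxidation), and facial discrimination at the planar C2' enolate carbon may be poor. The fallback sets out from 19 and comes back at 21: oxidation of 19 with PbO2 in AcOH/benzene at rt (dehydrodimerisation of 3-alkyl-2-hydroxy-1,4-naphthoquinones by a one-electron oxidant is a known reaction type) should give the racemate, that is 21 together with (R)-5,6,8-tris(benzyloxy)-2-{[5,6,8-tris(benzyloxy)-2-ethyl-1,4-dioxo-1,4-dihydronaphthalen-3-yl]oxy}-2-ethylnaphthalene-1,3,4(2H)-trione F1. The enantiomers are then separated by preparative HPLC on a chiral stationary phase (amylose tris(3,5-dimethylphenylcarbamate)).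

Step 6. Steric approach control may override the electronic bias, so that the lithioallene adds to the other carbonyl (C7) or adds twice. The fallback sets out from 3 and comes back at 15, and fixes the regiochemistry by construction. Step 3 is stopped after the acid hydrolysis and the two ketols are separated by chromatography; ketol 8 has its only carbonyl at the carbon that must receive the allene and cannot enolise, while ketol 9 can still be oxidised to 10. Silylation of 8 (TBSCl, imidazole, DMF) should give 2,4,5-tris(benzyloxy)-8-(tert-butyldimethylsilyloxy)bicyclo[4.2.0]octa-1,3,5-trien-7-one F2. Addition of 14 at −78 °C should give 2,3,5-tris(benzyloxy)-7-(tert-butyldimethylsilyloxy)-8-(1-methoxybuta-1,2-dien-1-yl)bicyclo[4.2.0]octa-1,3,5-trien-8-ol F3. Desilylation (TBAF, THF, 0 °C) should give 2,3,5-tris(benzyloxy)-8-(1-methoxybuta-1,2-dien-1-yl)bicyclo[4.2.0]octa-1,3,5-triene-7,8-diol F4. Oxidation of the secondary benzylic alcohol (Dess–Martin periodinane, NaHCO3, CH2Cl2) rejoins the route at 15.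

Step 10. The Lewis acid may cleave the vinylogous ester link between the halves by addition–elimination at C3, or debenzylation may stall at the two non-peri positions. The fallback sets out from 19 and comes back at 22, moving the debenzylation to the monomer stage, where there is no inter-half link and the conditions can be forced. BCl3, C6HMe5, CH2Cl2, −78 → 0 °C should give 2-ethyl-3,5,6,8-tetrahydroxy-1,4-naphthoquinone F5. Silylation (TBSOTf, 2,6-lutidine, CH2Cl2) should give 3,5,6,8-tetrakis(tert-butyldimethylsilyloxy)-2-ethyl-1,4-naphthoquinone F6. An aqueous NaHCO3/MeOH work-up, which hydrolyses only the labile vinylogous silyl ester at O3, should give 5,6,8-tris(tert-butyldimethylsilyloxy)-2-ethyl-3-hydroxy-1,4-naphthoquinone F7. Coupling under the conditions of step 9 should give (S)-5,6,8-tris(tert-butyldimethylsilyloxy)-2-{[5,6,8-tris(tert-butyldimethylsilyloxy)-2-ethyl-1,4-dioxo-1,4-dihydronaphthalen-3-yl]oxy}-2-ethylnaphthalene-1,3,4(2H)-trione F8. Desilylation with HF·pyridine in THF at 0 °C then gives 22.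

**Further compounds**

F1 | step 9 | (R)-5,6,8-tris(benzyloxy)-2-{[5,6,8-tris(benzyloxy)-2-ethyl-1,4-dioxo-1,4-dihydronaphthalen-3-yl]oxy}-2-ethylnaphthalene-1,3,4(2H)-trione | CCC1=C(O[C@@]2(CC)C(=O)C(=O)c3c(OCc4ccccc4)c(OCc4ccccc4)cc(OCc4ccccc4)c3C2=O)C(=O)c2c(OCc3ccccc3)c(OCc3ccccc3)cc(OCc3ccccc3)c2C1=O
F2 | step 6 | 2,4,5-tris(benzyloxy)-8-(tert-butyldimethylsilyloxy)bicyclo[4.2.0]octa-1,3,5-trien-7-one | O=C1C(O[Si](C)(C)C(C)(C)C)c2c(OCc3ccccc3)cc(OCc3ccccc3)c(OCc3ccccc3)c12
F3 | step 6 | 2,3,5-tris(benzyloxy)-7-(tert-butyldimethylsilyloxy)-8-(1-methoxybuta-1,2-dien-1-yl)bicyclo[4.2.0]octa-1,3,5-trien-8-ol | CC=C=C(OC)C1(O)C(O[Si](C)(C)C(C)(C)C)c2c(OCc3ccccc3)cc(OCc3ccccc3)c(OCc3ccccc3)c12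
F4 | step 6 | 2,3,5-tris(benzyloxy)-8-(1-methoxybuta-1,2-dien-1-yl)bicyclo[4.2.0]octa-1,3,5-triene-7,8-diol | CC=C=C(OC)C1(O)C(O)c2c(OCc3ccccc3)cc(OCc3ccccc3)c(OCc3ccccc3)c12
F5 | step 10 | 2-ethyl-3,5,6,8-tetrahydroxy-1,4-naphthoquinone | CCC1=C(O)C(=O)c2c(O)c(O)cc(O)c2C1=O
F6 | step 10 | 3,5,6,8-tetrakis(tert-butyldimethylsilyloxy)-2-ethyl-1,4-naphthoquinone | CCC1=C(O[Si](C)(C)C(C)(C)C)C(=O)c2c(O[Si](C)(C)C(C)(C)C)c(O[Si](C)(C)C(C)(C)C)cc(O[Si](C)(C)C(C)(C)C)c2C1=O
F7 | step 10 | 5,6,8-tris(tert-butyldimethylsilyloxy)-2-ethyl-3-hydroxy-1,4-naphthoquinone | CCC1=C(O)C(=O)c2c(O[Si](C)(C)C(C)(C)C)c(O[Si](C)(C)C(C)(C)C)cc(O[Si](C)(C)C(C)(C)C)c2C1=O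
F8 | step 10 | (S)-5,6,8-tris(tert-butyldimethylsilyloxy)-2-{[5,6,8-tris(tert-butyldimethylsilyloxy)-2-ethyl-1,4-dioxo-1,4-dihydronaphthalen-3-yl]oxy}-2-ethylnaphthalene-1,3,4(2H)-trione | CCC1=C(O[C@]2(CC)C(=O)C(=O)c3c(O[Si](C)(C)C(C)(C)C)c(O[Si](C)(C)C(C)(C)C)cc(O[Si](C)(C)C(C)(C)C)c3C2=O)C(=O)c2c(O[Si](C)(C)C(C)(C)C)c(O[Si](C)(C)C(C)(C)C)cc(O[Si](C)(C)C(C)(C)C)c2C1=O
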